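The decalin is opened at the ring-fusion bond C5–C10 and at C3–C4 (eudesmane numbering), which unfolds rings A and B into one acyclic chain. The key step exploits the methyl-bearing quaternary C10 and the oxidised C15 on C4: hydrogen-atom transfer to a C10=C14 methylidene gives the tertiary C10 radical, which closes ring B on C5 of a C5=C4–C15 enal, echoing the biosynthetic C10-to-C5 closure of a germacrane; the resulting C4 enolate closes ring A by aldol attack on the C3 aldehyde. The precursor is a linear 8-methylideneundec-2-enedial whose only stereocentre, C7, carries a malonate (masked acrylate) installed by iminium catalysis. Dehydration, reduction, methylenation and esterification finish.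

Key step: step 7

Remark: ring atoms are named by eudesmane numbering (C1–C10 in the decalin, C14 the angular methyl on C10, C15 the oxygenated carbon on C4, C11–C13 the acrylate unit on C7). 2-Bromohexa-1,5-diene is assumed not to be a stock item and is made in step 1. The sense of induction in step 4 is taken from the usual face-shielding model of the silyl prolinol catalyst.

Step 1
Reactants: 1 allylmagnesium bromide; 2 2,3-dibromoprop-1-ene
Product: 3 2-bromohexa-1,5-diene
Conditions: Et2O, 0 °C to rt
Reagents that add atoms: allylmagnesium bromide (1), C=CC[Mg]Br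
Why: SN2 displacement of the allylic bromide by the allyl Grignard reagent (the vinylic C–Br bond is inert without a catalyst), a known way to 2-bromo-1,5-dienes; no stereocentre is formed.

Step 2
Reactants: 3 2-bromohexa-1,5-diene; 4 2-(2-bromoethyl)-1,3-dioxolane
Product: 6 2-(3-methylidenehept-6-en-1-yl)-1,3-dioxolane, via Grignard reagent 5 (not isolated)
Conditions: 4, Mg, THF, 25 °C; then 3, PdCl2(dppf) (3 mol%), THF, 0 °C to rt
Reagents that add atoms: 2-(2-bromoethyl)-1,3-dioxolane (4), BrCCC1OCCO1, used as its Grignard reagent 5, Br[Mg]CCC1OCCO1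
Why: Kumada–Corriu coupling of a primary alkyl Grignard reagent with a vinyl bromide, in which the wide-bite-angle dppf ligand favours reductive elimination over β-hydride elimination; the Grignard reagent is kept at or below room temperature because it fragments on warming.

Step 3
Reactants: 6 2-(3-methylidenehept-6-en-1-yl)-1,3-dioxolane; 7 (E)-crotonaldehyde
Product: 8 (2E)-8-(1,3-dioxolan-2-yl)-6-methylideneoct-2-enal
Conditions: second-generation Hoveyda–Grubbs catalyst, RuCl2(H2IMes)(=CH-C6H4-2-OiPr) (3 mol%), crotonaldehyde (4 equiv), CH2Cl2, 40 °C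
Reagents that add atoms: (E)-crotonaldehyde (7), C/C=C/C=O
Why: Olefin cross-metathesis: the monosubstituted alkene couples with the electron-poor partner used in excess, the 1,1-disubstituted methylidene is too hindered to compete, and the conjugated product forms as the (E)-isomer.

Step 4
Reactants: 8 (2E)-8-(1,3-dioxolan-2-yl)-6-methylideneoct-2-enal; 9 dimethyl malonate
Product: 10 dimethyl 2-[(3R)-8-(1,3-dioxolan-2-yl)-6-methylidene-1-oxooctan-3-yl]propanedioate
Conditions: (S)-α,α-bis[3,5-bis(trifluoromethyl)phenyl]prolinol trimethylsilyl ether (10 mol%), EtOH, 0 °C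
Reagents that add atoms: dimethyl malonate (9), COC(=O)CC(=O)OC
Why: Iminium-ion-catalysed Michael addition: the (E)-iminium ion of 8 is shielded on one face by the diaryl(silyloxy)methyl group, so the malonate adds to C7 from the open face, which corresponds to the (R) configuration.

Step 5
Reactants: 10 dimethyl 2-[(3R)-8-(1,3-dioxolan-2-yl)-6-methylidene-1-oxooctan-3-yl]propanedioate; 11 (triphenylphosphoranylidene)acetaldehyde
Product: 12 dimethyl 2-[(2E,5R)-10-(1,3-dioxolan-2-yl)-8-methylidene-1-oxodec-2-en-5-yl]propanedioate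
Conditions: toluene, 80 °C
Reagents that add atoms: (triphenylphosphoranylidene)acetaldehyde (11), O=CC=P(c1ccccc1)(c1ccccc1)c1ccccc1
Why: Wittig olefination with a stabilised formyl ylide gives the (E)-enal under neutral conditions that avoid retro-Michael loss of the malonate; C7 is untouched.

Step 6
Reactants: 12 dimethyl 2-[(2E,5R)-10-(1,3-dioxolan-2-yl)-8-methylidene-1-oxodec-2-en-5-yl]propanedioate
Product: 13 dimethyl 2-[(2E,5R)-8-methylidene-1,11-dioxoundec-2-en-5-yl]propanedioate
Conditions: 1 M aq. HCl, THF, rt
Reagents that add atoms: water, O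
Why: Acid-catalysed hydrolysis of the dioxolane liberates the C3 aldehyde; the enal, the methylidene and the malonate should tolerate dilute acid at room temperature.

Step 7
Reactants: 13 dimethyl 2-[(2E,5R)-8-methylidene-1,11-dioxoundec-2-en-5-yl]propanedioate
Product: 15 dimethyl 2-[(2R,4aS,8aS)-8-formyl-7-hydroxy-4a-methyldecahydronaphthalen-2-yl]propanedioate (C3/C4 epimer mixture), via monocyclic iron enolate 14 (not isolated)
Conditions: Fe(acac)3 (30 mol%), PhSiH3 (2 equiv), EtOH/(CH2OH)2 (10:1), 0.01 M, argon, 0 °C to rt
Reagents that add atoms: none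
Why: The iron hydride formed from Fe(acac)3 and PhSiH3 transfers a hydrogen atom to the terminal carbon (C14) of the electron-rich 1,1-disubstituted alkene, the tertiary C10 radical adds to C5 of the enal (Giese addition), and divalent iron reduces the α-formyl radical to iron enolate 14, whose C4 attacks the C3 aldehyde. The closest known reaction type is the hydrogen-atom-transfer-initiated radical conjugate addition–aldol (radical–polar crossover) annulation, and the first bond copies the biosynthetic closure of a C10 cation onto C5. Ring B closes 6-exo-trig (radical) and ring A closes 6-(enolexo)-exo-trig (aldol). C5 is set by C7 through a chair transition state with the malonate and the enal both equatorial (C5–H α, trans to the C7 substituent); C10 is set in the same transition state and needs the 3-oxopropyl arm, not the methyl group, in the equatorial site, which is favoured only by the slightly larger effective size of the arm, while C3 and C4 form as a mixture that step 8 erases. The step needs chemoselective hydrogen-atom transfer to the alkene and not the enal (electron-rich alkenes react faster with the metal hydride), enolate formation at C4 and not C2 (the crossover occurs at the carbon that carried the radical), and high dilution against intermolecular addition. The methyl/arm discrimination at C10 is the weak point: the arm-axial epimer would close to the cis-fused isomer, which is removed after step 8.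

Step 8
Reactants: 15 dimethyl 2-[(2R,4aS,8aS)-8-formyl-7-hydroxy-4a-methyldecahydronaphthalen-2-yl]propanedioate
Product: 16 dimethyl 2-[(2R,4aS,8aR)-8-formyl-4a-methyl-1,2,3,4,4a,5,6,8a-octahydronaphthalen-2-yl]propanedioate
Conditions: MsCl, Et3N, CH2Cl2, 0 °C to rt
Reagents that add atoms: none
Why: Mesylation of the C3 alcohol and E1cB elimination through the enolisable C4–H converts all C3/C4 epimers into the conjugated enal (the only α-hydrogen is on C4, so the alkene can form only between C3 and C4); C5, C7 and C10 are not affected.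

Step 9
Reactants: 16 dimethyl 2-[(2R,4aS,8aR)-8-formyl-4a-methyl-1,2,3,4,4a,5,6,8a-octahydronaphthalen-2-yl]propanedioate
Product: 17 dimethyl 2-[(2R,4aS,8aR)-8-(hydroxymethyl)-4a-methyl-1,2,3,4,4a,5,6,8a-octahydronaphthalen-2-yl]propanedioate
Conditions: NaBH4, CeCl3·7H2O, MeOH, −40 °C
Reagents that add atoms: none
Why: Luche reduction: cerium-activated 1,2-delivery of hydride reduces the enal to the allylic alcohol and leaves the malonate esters untouched.

Step 10
Reactants: 17 dimethyl 2-[(2R,4aS,8aR)-8-(hydroxymethyl)-4a-methyl-1,2,3,4,4a,5,6,8a-octahydronaphthalen-2-yl]propanedioate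
Product: 18 2-[(2R,4aS,8aR)-8-(hydroxymethyl)-4a-methyl-1,2,3,4,4a,5,6,8a-octahydronaphthalen-2-yl]-3-methoxy-3-oxopropanoic acid (C11 epimer mixture)
Conditions: KOH (1.05 equiv), MeOH, 0 °C to rt; then 1 M aq. HCl
Reagents that add atoms: potassium hydroxide, [K+].[OH-]
Why: Monosaponification of a malonate: after the first hydrolysis the carboxylate deactivates the remaining ester, and the new C11 centre is a mixture that step 11 erases.

Step 11
Reactants: 18 2-[(2R,4aS,8aR)-8-(hydroxymethyl)-4a-methyl-1,2,3,4,4a,5,6,8a-octahydronaphthalen-2-yl]-3-methoxy-3-oxopropanoic acid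
Product: 19 methyl 2-[(2R,4aR,8aR)-8-(hydroxymethyl)-4a-methyl-1,2,3,4,4a,5,6,8a-octahydronaphthalen-2-yl]prop-2-enoate
Conditions: paraformaldehyde, Et2NH, THF, reflux
Reagents that add atoms: formaldehyde (as paraformaldehyde), C=O
Why: Decarboxylative Mannich methylenation of a malonic half-ester: the Mannich base loses CO2 and Et2NH to give the 2-substituted acrylate (C11=C13) without touching C7.

Step 12
Reactants: 19 methyl 2-[(2R,4aR,8aR)-8-(hydroxymethyl)-4a-methyl-1,2,3,4,4a,5,6,8a-octahydronaphthalen-2-yl]prop-2-enoate; 20 (E)-4-hydroxycinnamic acid (p-coumaric acid)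
Product: 21 methyl 2-[(2R,4aR,8aR)-8-({[(2E)-3-(4-hydroxyphenyl)prop-2-enoyl]oxy}methyl)-4a-methyl-1,2,3,4,4a,5,6,8a-octahydronaphthalen-2-yl]prop-2-enoate (CNP0161949.1)
Conditions: PPh3, DIAD, THF, 0 °C to rt
Reagents that add atoms: (E)-4-hydroxycinnamic acid (20), OC(=O)/C=C/c1ccc(O)cc1
Why: Mitsunobu esterification: the carboxylic acid, far more acidic than the phenol, is the pronucleophile that displaces the oxyphosphonium group at the primary C15 by SN2, so neither the phenol nor a stereocentre is involved and the (E)-alkene of 20 is retained.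

Compound list
1 | allylmagnesium bromide | C=CC[Mg]Br | starting material
2 | 2,3-dibromoprop-1-ene | C=C(Br)CBr | starting material
3 | 2-bromohexa-1,5-diene | C=CCCC(Br)=C | intermediate
4 | 2-(2-bromoethyl)-1,3-dioxolane | BrCCC1OCCO1 | starting material
5 | [2-(1,3-dioxolan-2-yl)ethyl]magnesium bromide | Br[Mg]CCC1OCCO1 | intermediate
6 | 2-(3-methylidenehept-6-en-1-yl)-1,3-dioxolane | C=CCCC(=C)CCC1OCCO1 | intermediate
7 | (E)-crotonaldehyde | C/C=C/C=O | starting material
8 | (2E)-8-(1,3-dioxolan-2-yl)-6-methylideneoct-2-enal | O=C/C=C/CCC(=C)CCC1OCCO1 | intermediate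
9 | dimethyl malonate | COC(=O)CC(=O)OC | starting material
10 | dimethyl 2-[(3R)-8-(1,3-dioxolan-2-yl)-6-methylidene-1-oxooctan-3-yl]propanedioate | O=CC[C@H](C(C(=O)OC)C(=O)OC)CCC(=C)CCC1OCCO1 | intermediate
11 | (triphenylphosphoranylidene)acetaldehyde | O=CC=P(c1ccccc1)(c1ccccc1)c1ccccc1 | starting material
12 | dimethyl 2-[(2E,5R)-10-(1,3-dioxolan-2-yl)-8-methylidene-1-oxodec-2-en-5-yl]propanedioate | O=C/C=C/C[C@H](C(C(=O)OC)C(=O)OC)CCC(=C)CCC1OCCO1 | intermediate
13 | dimethyl 2-[(2E,5R)-8-methylidene-1,11-dioxoundec-2-en-5-yl]propanedioate | O=C/C=C/C[C@H](C(C(=O)OC)C(=O)OC)CCC(=C)CCC=O | intermediate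
14 | monocyclic iron enolate, ring B closed, drawn as the free enolate: cyclohexane carrying the malonate at C7, methyl and 3-oxopropyl at C10 and the 2-oxidoethenyl group at C5 (C5–H α, C10–CH3 β, C7 side chain β) | COC(=O)C(C(=O)OC)[C@@H]1CC[C@@](C)(CCC=O)[C@H](C=C[O-])C1 | intermediate
15 | dimethyl 2-[(2R,4aS,8aS)-8-formyl-7-hydroxy-4a-methyldecahydronaphthalen-2-yl]propanedioate, trans-fused, epimer mixture at the carbinol carbon C3 and the formyl-bearing carbon C4 | COC(=O)C(C(=O)OC)[C@@H]1CC[C@@]2(C)CCC(O)C(C=O)[C@@H]2C1 | intermediate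
16 | dimethyl 2-[(2R,4aS,8aR)-8-formyl-4a-methyl-1,2,3,4,4a,5,6,8a-octahydronaphthalen-2-yl]propanedioate | COC(=O)C(C(=O)OC)[C@@H]1CC[C@@]2(C)CCC=C(C=O)[C@@H]2C1 | intermediate
17 | dimethyl 2-[(2R,4aS,8aR)-8-(hydroxymethyl)-4a-methyl-1,2,3,4,4a,5,6,8a-octahydronaphthalen-2-yl]propanedioate | COC(=O)C(C(=O)OC)[C@@H]1CC[C@@]2(C)CCC=C(CO)[C@@H]2C1 | intermediate
18 | 2-[(2R,4aS,8aR)-8-(hydroxymethyl)-4a-methyl-1,2,3,4,4a,5,6,8a-octahydronaphthalen-2-yl]-3-methoxy-3-oxopropanoic acid, epimer mixture at C11 | COC(=O)C(C(=O)O)[C@@H]1CC[C@@]2(C)CCC=C(CO)[C@@H]2C1 | intermediate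
19 | methyl 2-[(2R,4aR,8aR)-8-(hydroxymethyl)-4a-methyl-1,2,3,4,4a,5,6,8a-octahydronaphthalen-2-yl]prop-2-enoate | C=C(C(=O)OC)[C@@H]1CC[C@@]2(C)CCC=C(CO)[C@@H]2C1 | intermediate
20 | (E)-4-hydroxycinnamic acid (p-coumaric acid) | OC(=O)/C=C/c1ccc(O)cc1 | starting material
21 | methyl 2-[(2R,4aR,8aR)-8-({[(2E)-3-(4-hydroxyphenyl)prop-2-enoyl]oxy}methyl)-4a-methyl-1,2,3,4,4a,5,6,8a-octahydronaphthalen-2-yl]prop-2-enoate | C=C(C(=O)OC)[C@@H]1CC[C@@]2(C)CCC=C(COC(=O)/C=C/c3ccc(O)cc3)[C@@H]2C1 | target

Total step count: 12. Longest linear sequence: 12 steps (steps 1 to 12; all coupling partners are purchased).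

Steps most likely to fail

Step 7 (key step). The iron enolate may be protonated by ethanol, the glycol or the acidic malonate C–H before it reaches C3, so that the cascade stops after ring B. In addition, weak discrimination between the methyl group and the 3-oxopropyl arm on the C10 radical would divert material to the cis-fused C10 epimer. The fallback sets out from 12 and comes back at 16, and separates the two ring closures.
- Acetal 12 is cyclised with Fe(acac)3/PhSiH3 in EtOH, where the C4 enolate is simply protonated, to give the monocyclic aldehyde acetal F1 (ring B only).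
- TMSCl/Et3N in DMF converts its aldehyde into the trimethylsilyl enol ether F2.
- TiCl4 in CH2Cl2 at −78 °C opens the dioxolane to an oxocarbenium ion at C3, which the enol ether captures through C4 (intramolecular Mukaiyama aldol with an acetal), giving the β-(2-hydroxyethoxy) aldehyde F3.
- DBU eliminates ethylene glycol by E1cB to give 16.

The enol ether fixes the nucleophile at C4 and the acetal fixes the electrophile at C3, so no enolate lifetime is needed. This variant does not change the face selectivity at C10; the C10 epimer is removed by chromatography at F1.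

Step 4. Slow iminium turnover with a β-alkyl enal, competing 1,2-addition and erosion of enantioselectivity may spoil the C7 centre. The fallback sets out from 8 and comes back at 10, and sets C7 by iridium-catalysed allylic alkylation.
- NaBH4/CeCl3·7H2O reduces 8 to the allylic alcohol F4.
- ClCO2Me/pyridine gives the methyl carbonate F5.
- [Ir(cod)Cl]2 with a chiral phosphoramidite ligand (the enantiomer that delivers the R product) and sodium dimethyl malonate (from 9 and NaH) in THF gives the branched malonate F6 by attack at the substituted allyl terminus.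
- Disiamylborane hydroborates only the monosubstituted vinyl group and NaBO3 oxidation gives the primary alcohol F7.
- Dess–Martin periodinane gives 10.

Step 12. The alkoxyphosphonium ion may alkylate the free phenol, or the carboxylate may attack the allylic system in the SN2′ sense. The fallback sets out from 19 and comes back at 21, and uses acylation with a phenol-protected acid.
- 19 is esterified with (E)-4-acetoxycinnamic acid (EDC·HCl, DMAP, CH2Cl2) to give the aryl acetate F8.
- The aryl acetate alone is cleaved with NH4OAc in aqueous MeOH to give 21.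

Further compounds
F1 | step 7 | dimethyl 2-{4-[2-(1,3-dioxolan-2-yl)ethyl]-4-methyl-3-(2-oxoethyl)cyclohexyl}propanedioate (C5, C7, C10 as in 16) | COC(=O)C(C(=O)OC)[C@@H]1CC[C@@](C)(CCC2OCCO2)[C@H](CC=O)C1
F2 | step 7 | trimethylsilyl enol ether of F1 | COC(=O)C(C(=O)OC)[C@@H]1CC[C@@](C)(CCC2OCCO2)[C@H](C=CO[Si](C)(C)C)C1
F3 | step 7 | dimethyl 2-[8-formyl-7-(2-hydroxyethoxy)-4a-methyldecahydronaphthalen-2-yl]propanedioate (trans-fused, C5, C7, C10 as in 15) | COC(=O)C(C(=O)OC)[C@@H]1CC[C@@]2(C)CCC(OCCO)C(C=O)[C@@H]2C1
F4 | step 4 | (2E)-8-(1,3-dioxolan-2-yl)-6-methylideneoct-2-en-1-ol | OC/C=C/CCC(=C)CCC1OCCO1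
F5 | step 4 | (2E)-8-(1,3-dioxolan-2-yl)-6-methylideneoct-2-en-1-yl methyl carbonate | COC(=O)OC/C=C/CCC(=C)CCC1OCCO1
F6 | step 4 | dimethyl 2-[(3R)-8-(1,3-dioxolan-2-yl)-6-methylideneoct-1-en-3-yl]propanedioate | C=C[C@H](C(C(=O)OC)C(=O)OC)CCC(=C)CCC1OCCO1
F7 | step 4 | dimethyl 2-[(3R)-8-(1,3-dioxolan-2-yl)-1-hydroxy-6-methylideneoctan-3-yl]propanedioate | OCC[C@H](C(C(=O)OC)C(=O)OC)CCC(=C)CCC1OCCO1
F8 | step 12 | methyl 2-[(2R,4aR,8aR)-8-({[(2E)-3-(4-acetoxyphenyl)prop-2-enoyl]oxy}methyl)-4a-methyl-1,2,3,4,4a,5,6,8a-octahydronaphthalen-2-yl]prop-2-enoate | C=C(C(=O)OC)[C@@H]1CC[C@@]2(C)CCC=C(COC(=O)/C=C/c3ccc(OC(C)=O)cc3)[C@@H]2C1
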